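**Plan**

- Rings are lettered A to D from the terminal aryloxyphloroglucinol (A) to the trihydroxyphenyl ring (D). The retrosynthesis first removes seven O-methyl groups, then cuts ring A at C2–C3 (ether-bearing carbon to a phenol carbon) back to a 6-(aryloxymethyl)-4-methoxy-2-pyranone, and cuts the O–CH2 bond of that pyranone to a phenol and 6-(bromomethyl)-4-methoxy-2-pyranone.
- Ring B is taken apart by the same two cuts. The ring C phenol oxygen is traced to a C–H borylation/oxidation and the C–D bond to a Suzuki–Miyaura coupling.
- Forward order: D–C biaryl, ring C phenol, pyranone ether, fold to ring B, alkylation of one of the two equivalent ring B hydroxyls with a second pyranone, fold to ring A, demethylation.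
- Enabling feature: in rings A and B the carbon carrying the ether oxygen (C2) lies between two hydroxylated carbons (C1, C3) with the third oxygen at C5. This is the pattern a 6-aryloxy-3,5-dioxohexanoate gives when its aryloxy-bearing C6 closes onto the ester carbon C1.
- Stereochemistry: none to set. The target has no stereocentre, and both rings on the C–D axis are symmetric about it.

Key step: step 7

Remark: compounds 1, 2 and 6 are taken as purchasable, and the methyl ethers serve as the only protecting groups throughout.

**Route**

Step 1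
Reactants: 1 2-bromo-1,3-dimethoxybenzene; 2 (2,4,6-trimethoxyphenyl)boronic acid
Product: 3 2,2',4,6,6'-pentamethoxy-1,1'-biphenyl
Conditions: Pd(OAc)2 (cat.), SPhos, K3PO4, toluene/H2O, 100 °C, excess 2
Reagents that add atoms: none
Why: Suzuki–Miyaura coupling, in which SPhos-ligated zerovalent palladium inserts into the hindered C–Br bond of 1 and the bulky electron-rich phosphine speeds transmetalation and reductive elimination enough for the tetra-ortho-methoxy biaryl to form ahead of protodeboronation of 2.

Step 2
Reactants: 3 2,2',4,6,6'-pentamethoxy-1,1'-biphenyl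
Product: 5 3,5-dimethoxy-4-(2,4,6-trimethoxyphenyl)phenol, via pinacol boronate 4 (not isolated)
Conditions: [Ir(OMe)(cod)]2 (cat.), dtbpy, B2pin2, THF, 80 °C; then NaOH, H2O2, THF/H2O, 0 °C to rt; acidic work-up
Reagents that add atoms: hydrogen peroxide, OO (phenolic oxygen of 5); bis(pinacolato)diboron, CC1(C)OB(OC1(C)C)B1OC(C)(C)C(C)(C)O1 (boryl group of intermediate 4 only, no atom of it remains in 5)
Why: Iridium-catalysed C–H borylation is sterically governed and the only C–H bond of 3 without an ortho substituent is the one para to the biaryl bond on the dimethoxy ring (both C–H bonds of the trimethoxy ring sit between two methoxy groups), so a single boronate 4 should form, and basic peroxide oxidation (aryl migration from boron to oxygen) converts it into phenol 5.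

Step 3
Reactants: 6 4-methoxy-6-methyl-2H-pyran-2-one
Product: 7 6-(bromomethyl)-4-methoxy-2H-pyran-2-one
Conditions: NBS, AIBN (cat.), PhCF3, reflux
Reagents that add atoms: N-bromosuccinimide, O=C1CCC(=O)N1Br
Why: Wohl–Ziegler bromination, in which radical initiation in a non-polar medium directs bromine to the allylic-type 6-methyl group rather than to ionic substitution at C3, a documented transformation of this pyranone.

Step 4
Reactants: 5 3,5-dimethoxy-4-(2,4,6-trimethoxyphenyl)phenol; 7 6-(bromomethyl)-4-methoxy-2H-pyran-2-one
Product: 8 6-{[3,5-dimethoxy-4-(2,4,6-trimethoxyphenyl)phenoxy]methyl}-4-methoxy-2H-pyran-2-one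
Conditions: K2CO3, acetone, reflux
Reagents that add atoms: none
Why: Williamson ether synthesis, in which the unhindered phenoxide of 5 displaces the primary, pyranone-activated bromide of 7 by SN2 while the mild carbonate base leaves the lactone intact.

Step 5
Reactants: 8 6-{[3,5-dimethoxy-4-(2,4,6-trimethoxyphenyl)phenoxy]methyl}-4-methoxy-2H-pyran-2-one
Product: 10 2-[3,5-dimethoxy-4-(2,4,6-trimethoxyphenyl)phenoxy]-5-methoxybenzene-1,3-diol, via ring-opened keto ester 9 (not isolated)
Conditions: NaOMe (excess), MeOH, reflux, Ar; then aq. HCl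
Reagents that add atoms: sodium methoxide, C[O-].[Na+] (ester methoxy of intermediate 9 only, expelled again on ring closure, no atom of it remains in 10)
Why: Methoxide-induced pyranone-to-phloroglucinol isomerisation (lactone methanolysis followed by intramolecular Claisen condensation), in which opening of 8 gives the (2E)-keto ester 9, its aryloxy-bearing C6 enolate acylates onto the ester carbonyl in a 6-(enolendo)-exo-trig closure, and the cyclohexenedione formed tautomerises to the aromatic ring B of 10.

Step 6
Reactants: 10 2-[3,5-dimethoxy-4-(2,4,6-trimethoxyphenyl)phenoxy]-5-methoxybenzene-1,3-diol; 7 6-(bromomethyl)-4-methoxy-2H-pyran-2-one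
Product: 11 6-({2-[3,5-dimethoxy-4-(2,4,6-trimethoxyphenyl)phenoxy]-3-hydroxy-5-methoxyphenoxy}methyl)-4-methoxy-2H-pyran-2-one
Conditions: 7 (0.9 equiv), K2CO3 (1 equiv), DMF, 0 °C to rt
Reagents that add atoms: none
Why: Williamson ether synthesis on a diol whose two hydroxyls are equivalent by symmetry, so mono-alkylation can give only one constitutional isomer, while the bromide as limiting reagent should restrain double alkylation and allow unreacted 10 to be recovered.

Step 7
Reactants: 11 6-({2-[3,5-dimethoxy-4-(2,4,6-trimethoxyphenyl)phenoxy]-3-hydroxy-5-methoxyphenoxy}methyl)-4-methoxy-2H-pyran-2-one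
Product: 13 2-{2-[3,5-dimethoxy-4-(2,4,6-trimethoxyphenyl)phenoxy]-3-hydroxy-5-methoxyphenoxy}-5-methoxybenzene-1,3-diol, via ring-opened keto ester 12 (not isolated)
Conditions: NaOMe (excess), MeOH, reflux, Ar; then aq. HCl
Reagents that add atoms: sodium methoxide, C[O-].[Na+] (ester methoxy of intermediate 12 only, expelled again on ring closure, no atom of it remains in 13)
Why: Methoxide adds to the lactone carbonyl of 11 and opens the ring to keto ester 12, in which the ester and the CH2C(=O)CH2OAr arm remain cis across the enol ether double bond; the ketone enolate formed at the aryloxy-bearing carbon C6 then attacks the ester carbonyl C1, methoxide is expelled, and the resulting 2-aryloxy-5-methoxycyclohex-4-ene-1,3-dione tautomerises to the aromatic bis-phenoxide, so that the new bond joins the ether-bearing carbon C2 of ring A to C3. The closest known reaction type is the alkoxide-induced isomerisation of 4-methoxy-6-methyl-2-pyranone to phloroglucinol monomethyl ether (lactone opening followed by intramolecular Claisen condensation), and Claisen acylation at the carbon of aryloxymethyl ketones is itself familiar. Ring A closes in a 6-(enolendo)-exo-trig mode. No stereocentre is formed. The selectivity needed is reaction through the C6 enolate and not through the more acidic C4 position: enolisation is reversible in NaOMe/MeOH, the C4 enolate could only close a four-membered ring and so remains a resting state, while the C6 enolate is favoured inductively by the aryloxy oxygen and leads to an aromatic phenoxide that acts as the thermodynamic sink. Relactonisation to 11 and scrambling of the enol ether geometry are reversible and drain through the same channel, and the ring B phenoxide, meta to the ether oxygen, is a spectator.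

Step 8
Reactants: 13 2-{2-[3,5-dimethoxy-4-(2,4,6-trimethoxyphenyl)phenoxy]-3-hydroxy-5-methoxyphenoxy}-5-methoxybenzene-1,3-diol
Product: 14 2-{2-[3,5-dihydroxy-4-(2,4,6-trihydroxyphenyl)phenoxy]-3,5-dihydroxyphenoxy}benzene-1,3,5-triol
Conditions: BBr3 (excess), CH2Cl2, −78 °C to rt; then H2O, 0 °C
Reagents that add atoms: none
Why: Lewis acid-mediated ether cleavage, in which BBr3 coordinates each methoxy oxygen and bromide removes the methyl group by SN2, a pathway open only to alkyl–oxygen bonds, so the two diaryl ether links and the biaryl bond should persist while all seven methyl ethers are cleaved.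

**Compound list**

1 | 2-bromo-1,3-dimethoxybenzene | COc1cccc(OC)c1Br | starting material
2 | (2,4,6-trimethoxyphenyl)boronic acid | COc1cc(OC)c(B(O)O)c(OC)c1 | starting material
3 | 2,2',4,6,6'-pentamethoxy-1,1'-biphenyl | COc1cc(OC)c(-c2c(OC)cccc2OC)c(OC)c1 | intermediate
4 | 2-(2,2',4',6,6'-pentamethoxy-1,1'-biphenyl-4-yl)-4,4,5,5-tetramethyl-1,3,2-dioxaborolane | COc1cc(OC)c(-c2c(OC)cc(B3OC(C)(C)C(C)(C)O3)cc2OC)c(OC)c1 | intermediate
5 | 3,5-dimethoxy-4-(2,4,6-trimethoxyphenyl)phenol | COc1cc(OC)c(-c2c(OC)cc(O)cc2OC)c(OC)c1 | intermediate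
6 | 4-methoxy-6-methyl-2H-pyran-2-one | COC1=CC(=O)OC(C)=C1 | starting material
7 | 6-(bromomethyl)-4-methoxy-2H-pyran-2-one | COC1=CC(=O)OC(CBr)=C1 | intermediate
8 | 6-{[3,5-dimethoxy-4-(2,4,6-trimethoxyphenyl)phenoxy]methyl}-4-methoxy-2H-pyran-2-one | COC1=CC(=O)OC(COc2cc(OC)c(-c3c(OC)cc(OC)cc3OC)c(OC)c2)=C1 | intermediate
9 | methyl (2E)-6-[3,5-dimethoxy-4-(2,4,6-trimethoxyphenyl)phenoxy]-3-methoxy-5-oxohex-2-enoate | COC(=O)/C=C(/OC)CC(=O)COc1cc(OC)c(-c2c(OC)cc(OC)cc2OC)c(OC)c1 | intermediate
10 | 2-[3,5-dimethoxy-4-(2,4,6-trimethoxyphenyl)phenoxy]-5-methoxybenzene-1,3-diol | COc1cc(O)c(Oc2cc(OC)c(-c3c(OC)cc(OC)cc3OC)c(OC)c2)c(O)c1 | intermediate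
11 | 6-({2-[3,5-dimethoxy-4-(2,4,6-trimethoxyphenyl)phenoxy]-3-hydroxy-5-methoxyphenoxy}methyl)-4-methoxy-2H-pyran-2-one | COC1=CC(=O)OC(COc2cc(OC)cc(O)c2Oc2cc(OC)c(-c3c(OC)cc(OC)cc3OC)c(OC)c2)=C1 | intermediate
12 | methyl (2E)-6-{2-[3,5-dimethoxy-4-(2,4,6-trimethoxyphenyl)phenoxy]-3-hydroxy-5-methoxyphenoxy}-3-methoxy-5-oxohex-2-enoate | COC(=O)/C=C(/OC)CC(=O)COc1cc(OC)cc(O)c1Oc1cc(OC)c(-c2c(OC)cc(OC)cc2OC)c(OC)c1 | intermediate
13 | 2-{2-[3,5-dimethoxy-4-(2,4,6-trimethoxyphenyl)phenoxy]-3-hydroxy-5-methoxyphenoxy}-5-methoxybenzene-1,3-diol | COc1cc(O)c(Oc2cc(OC)cc(O)c2Oc2cc(OC)c(-c3c(OC)cc(OC)cc3OC)c(OC)c2)c(O)c1 | intermediate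
14 | 2-{2-[3,5-dihydroxy-4-(2,4,6-trihydroxyphenyl)phenoxy]-3,5-dihydroxyphenoxy}benzene-1,3,5-triol | Oc1cc(O)c(Oc2cc(O)cc(O)c2Oc2cc(O)c(-c3c(O)cc(O)cc3O)c(O)c2)c(O)c1 | target

**Count**

Total step count: 8. Longest linear sequence: 7 (steps 1, 2, 4, 5, 6, 7, 8). Step 3 is a one-step side branch whose product 7 is used in steps 4 and 6.

**Steps most likely to fail**

Step 7 (key step). C-acylation through the sparsely populated aryloxy-bearing enolate may be too slow, and the extra negative charge of the ring B phenoxide may slow it further. The reaction could then stall at the open-chain keto ester, and ester saponification by traces of hydroxide, drift of the enol ether double bond to the unproductive geometry and intermolecular aldol condensation could consume the material.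

The fallback sets out from 10 and brings ring A in intact. A copper-catalysed Ullmann-type etherification (CuI, picolinic acid, K3PO4, DMSO, 90 °C) with purchased 2-iodo-1,3,5-trimethoxybenzene, used in deficiency so that only one of the two equivalent hydroxyls reacts, should give 2-[3,5-dimethoxy-4-(2,4,6-trimethoxyphenyl)phenoxy]-5-methoxy-3-(2,4,6-trimethoxyphenoxy)phenol F1. BBr3 in CH2Cl2 then cleaves its nine methyl ethers, and the sequence comes back to the route at 14.

Step 5. This is the same fold in its first use, and the same course of failure applies: slow ring closure with loss of the opened keto ester to saponification and condensation.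

The fallback sets out from 5 and builds the C–O bond to an intact ring B:
- Purchased 5-methoxyresorcinol is protected with MOMCl and i-Pr2NEt as 1-methoxy-3,5-bis(methoxymethoxy)benzene F2.
- Directed ortho-lithiation (n-BuLi, THF, 0 °C) should occur between the two acetal groups, and an I2 quench gives 2-iodo-5-methoxy-1,3-bis(methoxymethoxy)benzene F3.
- Ullmann-type coupling of F3 with 5 (CuI, picolinic acid, K3PO4, DMSO, 90 °C) gives 5-[4-methoxy-2,6-bis(methoxymethoxy)phenoxy]-1,3-dimethoxy-2-(2,4,6-trimethoxyphenyl)benzene F4.
- HCl in MeOH removes both acetals, and the sequence comes back to the route at 10.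

Step 8. Cleavage may stop part-way when partly demethylated aryl borates precipitate. The free decaphenol may also be lost by air oxidation and irreversible adsorption during aqueous work-up and chromatography.

The fallback sets out from 13 and isolates the product through a stable derivative. The crude material from the BBr3 treatment is not purified but acetylated (Ac2O, pyridine, DMAP) to the decaacetate of 14, 2-{2-[3,5-diacetoxy-4-(2,4,6-triacetoxyphenyl)phenoxy]-3,5-diacetoxyphenoxy}benzene-1,3,5-triyl triacetate F5. This can be chromatographed on silica and separated from under-demethylated congeners. Methanolysis with catalytic NaOMe in MeOH under argon (Zemplén deacetylation), followed by neutralisation with an acidic resin, comes back to the route at 14.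

**Further compounds**

F1 | step 7 | 2-[3,5-dimethoxy-4-(2,4,6-trimethoxyphenyl)phenoxy]-5-methoxy-3-(2,4,6-trimethoxyphenoxy)phenol | COc1cc(OC)c(Oc2cc(OC)cc(O)c2Oc2cc(OC)c(-c3c(OC)cc(OC)cc3OC)c(OC)c2)c(OC)c1
F2 | step 5 | 1-methoxy-3,5-bis(methoxymethoxy)benzene | COCOc1cc(OC)cc(OCOC)c1
F3 | step 5 | 2-iodo-5-methoxy-1,3-bis(methoxymethoxy)benzene | COCOc1cc(OC)cc(OCOC)c1I
F4 | step 5 | 5-[4-methoxy-2,6-bis(methoxymethoxy)phenoxy]-1,3-dimethoxy-2-(2,4,6-trimethoxyphenyl)benzene | COCOc1cc(OC)cc(OCOC)c1Oc1cc(OC)c(-c2c(OC)cc(OC)cc2OC)c(OC)c1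
F5 | step 8 | 2-{2-[3,5-diacetoxy-4-(2,4,6-triacetoxyphenyl)phenoxy]-3,5-diacetoxyphenoxy}benzene-1,3,5-triyl triacetate | CC(=O)Oc1cc(OC(C)=O)c(Oc2cc(OC(C)=O)cc(OC(C)=O)c2Oc2cc(OC(C)=O)c(-c3c(OC(C)=O)cc(OC(C)=O)cc3OC(C)=O)c(OC(C)=O)c2)c(OC(C)=O)c1
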